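The route disconnects the C7–C(=O) bond and the C6–O bond of ring A (the phloroglucinol ring; 1-benzoxepine numbering) together, back to a C6–C7 aryne and the side-chain carboxylic acid. The key step exploits the 1,2,3-pattern C6(OH)–C7(acyl)–C8(O): the C8 acetal oxygen polarises the aryne, the carboxylate oxygen adds at C6 and the acyl group migrates to C7, so ketone and phenol arise in one operation on the intact oxepine. The precursor is the 3-methyl-2,5-dihydro-1-benzoxepine bearing C6 triflate, C7 trimethylsilyl and C8 methoxymethoxy groups. Its C6 oxygen is singled out by mono-etherification of a symmetric resorcinol before ring-closing metathesis, then unmasked from a directing carbamate.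

Key step: step 12

Remark: the target has no stereocentre and its only C=C bond is endocyclic, so no configuration has to be set. The first and fifth steps are statistical mono-functionalisations of symmetry-equivalent hydroxyls; they cost material but raise no regiochemical question.

Step 1
Reactants: 1 phloroglucinol (benzene-1,3,5-triol)
Product: 2 5-(methoxymethoxy)benzene-1,3-diol
Conditions: MOMCl (0.5 equiv), i-Pr2NEt, THF/DMF, 0 °C to rt; 1 in twofold excess
Reagents that add atoms: chloromethyl methyl ether, COCCl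
Why: O-alkylation of one of three equivalent phenols with a hard chloromethyl ether (acetal formation); with the triol in excess the mono-ether should dominate and the water-soluble triol is washed out.

Step 2
Reactants: 2 5-(methoxymethoxy)benzene-1,3-diol
Product: 3 5-(methoxymethoxy)-1,3-phenylene bis(N,N-diethylcarbamate)
Conditions: Et2NCOCl (2.5 equiv), K2CO3, MeCN, 80 °C
Reagents that add atoms: N,N-diethylcarbamoyl chloride, CCN(CC)C(Cl)=O
Why: O-carbamoylation (acyl substitution) of both phenols installs two strong, base-stable directing groups and leaves the acetal untouched.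

Step 3
Reactants: 3 5-(methoxymethoxy)-1,3-phenylene bis(N,N-diethylcarbamate); 4 allyl bromide (3-bromoprop-1-ene)
Product: 6 5-(methoxymethoxy)-2-(prop-2-en-1-yl)-1,3-phenylene bis(N,N-diethylcarbamate), via aryllithium 5 (not isolated)
Conditions: s-BuLi, TMEDA, THF, −78 °C; then CuBr·SMe2 (10 mol%), 4, −78 to −40 °C
Reagents that add atoms: none
Why: Directed ortho-metalation removes the C2–H flanked by the two carbamates (the strongest oxygen directors) in preference to the C–H between one carbamate and the acetal, and the aryllithium, kept cold to forestall the anionic Fries shift, is allylated under copper catalysis.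

Step 4
Reactants: 6 5-(methoxymethoxy)-2-(prop-2-en-1-yl)-1,3-phenylene bis(N,N-diethylcarbamate)
Product: 7 5-(methoxymethoxy)-2-(prop-2-en-1-yl)benzene-1,3-diol
Conditions: LiAlH4, THF, 0 to 65 °C; aq. potassium sodium tartrate
Reagents that add atoms: none
Why: Hydride reduction of aryl carbamates, in which LiAlH4 attacks the carbamoyl carbonyl and expels the phenoxide, should free both phenols while the allyl group and the acetal are inert.

Step 5
Reactants: 7 5-(methoxymethoxy)-2-(prop-2-en-1-yl)benzene-1,3-diol; 8 3-chloro-2-methylpropene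
Product: 9 5-(methoxymethoxy)-3-[(2-methylprop-2-en-1-yl)oxy]-2-(prop-2-en-1-yl)phenol
Conditions: 8 (0.9 equiv), K2CO3, NaI (cat.), acetone, 55 °C
Reagents that add atoms: none
Why: Williamson etherification in which the two phenols are equivalent by symmetry, so either gives the same mono-ether; the sub-stoichiometric chloride limits the bis-ether and unreacted diol is recycled.

Step 6
Reactants: 9 5-(methoxymethoxy)-3-[(2-methylprop-2-en-1-yl)oxy]-2-(prop-2-en-1-yl)phenol
Product: 10 8-(methoxymethoxy)-3-methyl-2,5-dihydro-1-benzoxepin-6-ol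
Conditions: second-generation Grubbs catalyst (5 mol%), CH2Cl2 (dilute), 40 °C
Reagents that add atoms: none
Why: Ring-closing olefin metathesis of the C-allyl and O-(2-methylallyl) groups should give the seven-membered ring with the trisubstituted C3=C4 alkene (cis by ring constraint), and the untouched phenol becomes the free C6 hydroxyl.

Step 7
Reactants: 10 8-(methoxymethoxy)-3-methyl-2,5-dihydro-1-benzoxepin-6-ol
Product: 11 8-(methoxymethoxy)-3-methyl-2,5-dihydro-1-benzoxepin-6-yl N-(propan-2-yl)carbamate
Conditions: i-PrNCO, Et3N (cat.), CH2Cl2, rt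
Reagents that add atoms: isopropyl isocyanate, CC(C)N=C=O
Why: Base-catalysed addition of the phenol to an isocyanate gives an N-monoalkyl carbamate that directs metalation and can later be removed under mild base.

Step 8
Reactants: 11 8-(methoxymethoxy)-3-methyl-2,5-dihydro-1-benzoxepin-6-yl N-(propan-2-yl)carbamate
Product: 15 8-(methoxymethoxy)-3-methyl-7-(trimethylsilyl)-2,5-dihydro-1-benzoxepin-6-yl N-(propan-2-yl)carbamate, via N-silyl carbamate 12 (not isolated), via C7 aryllithium 13 (not isolated), via N-silyl C7-silyl carbamate 14 (not isolated)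
Conditions: TBSOTf, TMEDA, Et2O, 0 °C to rt; n-BuLi (1.3 equiv), TMEDA, −78 °C; TMSCl, −78 °C; aq. NH4Cl
Reagents that add atoms: chlorotrimethylsilane, C[Si](C)(C)Cl
Why: Directed ortho-metalation after in-flask N-silylation of the N–H: C7 is the only position ortho to the carbamate and is also flanked by the C8 acetal, so lithiation there is cooperative and fast at −78 °C, silicon is introduced and the N–Si bond is hydrolysed at work-up.

Step 9
Reactants: 15 8-(methoxymethoxy)-3-methyl-7-(trimethylsilyl)-2,5-dihydro-1-benzoxepin-6-yl N-(propan-2-yl)carbamate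
Product: 17 8-(methoxymethoxy)-3-methyl-7-(trimethylsilyl)-2,5-dihydro-1-benzoxepin-6-yl trifluoromethanesulfonate, via silyl phenol 16 (not isolated)
Conditions: Et2NH, DBU, MeCN, 40 °C; then PhNTf2, rt
Reagents that add atoms: N-phenylbis(trifluoromethanesulfonimide), O=S(=O)(N(c1ccccc1)S(=O)(=O)C(F)(F)F)C(F)(F)F
Why: E1cB cleavage of the N-monoalkyl carbamate (isopropyl isocyanate is lost and trapped by diethylamine as a urea) frees only the C6 phenoxide, without acid that would endanger the acetal or the aryl–silicon bond, and O-sulfonylation by the triflimide gives the o-silylaryl triflate.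

Step 10
Reactants: 18 3-(3,4-dihydroxyphenyl)propanoic acid
Product: 19 methoxymethyl 3-[3,4-bis(methoxymethoxy)phenyl]propanoate
Conditions: MOMCl (3.5 equiv), i-Pr2NEt, CH2Cl2, 0 °C to rt
Reagents that add atoms: chloromethyl methyl ether, COCCl
Why: Exhaustive O-alkylation of both phenols and the carboxylic acid with the chloromethyl ether gives the bis-acetal ester.

Step 11
Reactants: 19 methoxymethyl 3-[3,4-bis(methoxymethoxy)phenyl]propanoate
Product: 20 3-[3,4-bis(methoxymethoxy)phenyl]propanoic acid
Conditions: LiOH, THF/H2O, rt; then 1 M HCl to pH 4, 0 °C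
Reagents that add atoms: lithium hydroxide, [Li+].[OH-]
Why: Saponification of the acyloxymethyl ester; the aryl acetals are stable to hydroxide and survive the brief, cold, mildly acidic work-up.

Step 12
Reactants: 17 8-(methoxymethoxy)-3-methyl-7-(trimethylsilyl)-2,5-dihydro-1-benzoxepin-6-yl trifluoromethanesulfonate; 20 3-[3,4-bis(methoxymethoxy)phenyl]propanoic acid
Product: 23 3-[3,4-bis(methoxymethoxy)phenyl]-1-[6-hydroxy-8-(methoxymethoxy)-3-methyl-2,5-dihydro-1-benzoxepin-7-yl]propan-1-one, via aryne 21 (not isolated), via aryl anion ester 22 (not isolated)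
Conditions: CsF (6 equiv), 20 (2 equiv, pre-stirred with CsF), THF, 125 °C, sealed tube; aq. NH4Cl
Reagents that add atoms: none
Why: Fluoride attacks silicon and the C7 carbanion expels the C6 triflate to give the C6–C7 aryne 21; the inductively withdrawing C8 acetal oxygen distorts this aryne so that the caesium carboxylate of 20 attacks C6, the carbon remote from that oxygen, and the negative charge is placed on C7 beside it (22). The C7 anion then attacks the adjacent ester carbonyl through a four-membered transition state and the acyl C–O bond breaks (an anionic Fries-type 1,3-acyl shift), forming the C7–C(=O) bond and the C6 phenoxide, which is protonated at work-up. The closest known reaction type is the insertion of arynes from o-silylaryl triflates into the C–O bond of carboxylic acids to give o-hydroxyaryl ketones, run in hot THF where the aryl anion should be trapped by the ester faster than by a proton. No ring is closed and no stereocentre is formed. The selectivity needed is regiochemical (oxygen to C6, carbon to C7) and is secured by the oxygen substituent on C8 next to the aryne, as with 3-alkoxybenzynes; the excess of carboxylate over aryne keeps the product phenoxide and the oxepine alkene (ene reaction) from competing.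

Step 13
Reactants: 23 3-[3,4-bis(methoxymethoxy)phenyl]-1-[6-hydroxy-8-(methoxymethoxy)-3-methyl-2,5-dihydro-1-benzoxepin-7-yl]propan-1-one
Product: 24 3-(3,4-dihydroxyphenyl)-1-(6,8-dihydroxy-3-methyl-2,5-dihydro-1-benzoxepin-7-yl)propan-1-one
Conditions: HCl (1.5 M), MeOH/THF, 40 °C
Reagents that add atoms: none
Why: Acid-catalysed acetal solvolysis (transacetalisation to dimethoxymethane) should remove all three methoxymethyl groups, the one ortho to the ketone fastest, under conditions mild enough to spare the trisubstituted alkene and the allyl aryl ether.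

Compound list
1 | phloroglucinol (benzene-1,3,5-triol) | Oc1cc(O)cc(O)c1 | starting material
2 | 5-(methoxymethoxy)benzene-1,3-diol | COCOc1cc(O)cc(O)c1 | intermediate
3 | 5-(methoxymethoxy)-1,3-phenylene bis(N,N-diethylcarbamate) | CCN(CC)C(=O)Oc1cc(OCOC)cc(OC(=O)N(CC)CC)c1 | intermediate
4 | allyl bromide (3-bromoprop-1-ene) | C=CCBr | starting material
5 | [2,6-bis(diethylcarbamoyloxy)-4-(methoxymethoxy)phenyl]lithium | CCN(CC)C(=O)Oc1cc(OCOC)cc(OC(=O)N(CC)CC)c1[Li] | intermediate
6 | 5-(methoxymethoxy)-2-(prop-2-en-1-yl)-1,3-phenylene bis(N,N-diethylcarbamate) | C=CCc1c(OC(=O)N(CC)CC)cc(OCOC)cc1OC(=O)N(CC)CC | intermediate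
7 | 5-(methoxymethoxy)-2-(prop-2-en-1-yl)benzene-1,3-diol | C=CCc1c(O)cc(OCOC)cc1O | intermediate
8 | 3-chloro-2-methylpropene | CC(=C)CCl | starting material
9 | 5-(methoxymethoxy)-3-[(2-methylprop-2-en-1-yl)oxy]-2-(prop-2-en-1-yl)phenol | C=CCc1c(O)cc(OCOC)cc1OCC(C)=C | intermediate
10 | 8-(methoxymethoxy)-3-methyl-2,5-dihydro-1-benzoxepin-6-ol | CC1=CCc2c(O)cc(OCOC)cc2OC1 | intermediate
11 | 8-(methoxymethoxy)-3-methyl-2,5-dihydro-1-benzoxepin-6-yl N-(propan-2-yl)carbamate | CC1=CCc2c(OC(=O)NC(C)C)cc(OCOC)cc2OC1 | intermediate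
12 | 8-(methoxymethoxy)-3-methyl-2,5-dihydro-1-benzoxepin-6-yl N-[tert-butyl(dimethyl)silyl]-N-(propan-2-yl)carbamate | CC1=CCc2c(OC(=O)N(C(C)C)[Si](C)(C)C(C)(C)C)cc(OCOC)cc2OC1 | intermediate
13 | C7-lithio derivative of 12 | CC1=CCc2c(OC(=O)N(C(C)C)[Si](C)(C)C(C)(C)C)c([Li])c(OCOC)cc2OC1 | intermediate
14 | 8-(methoxymethoxy)-3-methyl-7-(trimethylsilyl)-2,5-dihydro-1-benzoxepin-6-yl N-[tert-butyl(dimethyl)silyl]-N-(propan-2-yl)carbamate | CC1=CCc2c(OC(=O)N(C(C)C)[Si](C)(C)C(C)(C)C)c([Si](C)(C)C)c(OCOC)cc2OC1 | intermediate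
15 | 8-(methoxymethoxy)-3-methyl-7-(trimethylsilyl)-2,5-dihydro-1-benzoxepin-6-yl N-(propan-2-yl)carbamate | CC1=CCc2c(OC(=O)NC(C)C)c([Si](C)(C)C)c(OCOC)cc2OC1 | intermediate
16 | 8-(methoxymethoxy)-3-methyl-7-(trimethylsilyl)-2,5-dihydro-1-benzoxepin-6-ol | CC1=CCc2c(O)c([Si](C)(C)C)c(OCOC)cc2OC1 | intermediate
17 | 8-(methoxymethoxy)-3-methyl-7-(trimethylsilyl)-2,5-dihydro-1-benzoxepin-6-yl trifluoromethanesulfonate | CC1=CCc2c(cc(OCOC)c([Si](C)(C)C)c2OS(=O)(=O)C(F)(F)F)OC1 | intermediate
18 | 3-(3,4-dihydroxyphenyl)propanoic acid | OC(=O)CCc1ccc(O)c(O)c1 | starting material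
19 | methoxymethyl 3-[3,4-bis(methoxymethoxy)phenyl]propanoate | COCOC(=O)CCc1ccc(OCOC)c(OCOC)c1 | intermediate
20 | 3-[3,4-bis(methoxymethoxy)phenyl]propanoic acid | OC(=O)CCc1ccc(OCOC)c(OCOC)c1 | intermediate
21 | 8-(methoxymethoxy)-3-methyl-6,7-didehydro-2,5-dihydro-1-benzoxepine (C6–C7 aryne) | CC1=CCC2=C(OC1)C=C(OCOC)C#C2 | intermediate
22 | caesium salt of the C7 carbanion of 8-(methoxymethoxy)-3-methyl-2,5-dihydro-1-benzoxepin-6-yl 3-[3,4-bis(methoxymethoxy)phenyl]propanoate | CC1=CCc2c(cc(OCOC)[c-]c2OC(=O)CCc3ccc(OCOC)c(OCOC)c3)OC1.[Cs+] | intermediate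
23 | 3-[3,4-bis(methoxymethoxy)phenyl]-1-[6-hydroxy-8-(methoxymethoxy)-3-methyl-2,5-dihydro-1-benzoxepin-7-yl]propan-1-one | CC1=CCc2c(cc(OCOC)c(C(=O)CCc3ccc(OCOC)c(OCOC)c3)c2O)OC1 | intermediate
24 | 3-(3,4-dihydroxyphenyl)-1-(6,8-dihydroxy-3-methyl-2,5-dihydro-1-benzoxepin-7-yl)propan-1-one | CC1=CCc2c(cc(O)c(C(=O)CCc3ccc(O)c(O)c3)c2O)OC1 | target

Total step count: 13. Longest linear sequence: 11 steps (steps 1–9, 12 and 13, from 1 to 24); the acid branch (steps 10 and 11) joins at step 12.

Steps most likely to fail

Step 12. The C7 aryl anion may be protonated before the acyl shift (leaving a plain C6 aryl ester), the carboxylate may add at C7 instead of C6, or the aryne may be consumed by an ene reaction with the oxepine alkene. The fallback is a Weinreb ketone synthesis on the same directed metalation, and it sets out from 11 and 20. Acid 20 is coupled with N,O-dimethylhydroxylamine (carbodiimide activation) to the Weinreb amide 3-[3,4-bis(methoxymethoxy)phenyl]-N-methoxy-N-methylpropanamide F1. Carbamate 11 is N-silylated and lithiated at C7 as in step 8 (12, then 13), and 13 is quenched with F1 at −78 °C to give the lithium hemiaminal adduct F2. Aqueous work-up collapses the adduct and hydrolyses the N–Si bond to the keto carbamate 7-{3-[3,4-bis(methoxymethoxy)phenyl]propanoyl}-8-(methoxymethoxy)-3-methyl-2,5-dihydro-1-benzoxepin-6-yl N-(propan-2-yl)carbamate F3. Diethylamine and DBU (as in step 9, without the triflimide) then remove the carbamate, and the route is rejoined at 23.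

Step 8. The doubly activated (benzylic and allylic) C5 methylene or the C2 methylene of the cyclic allyl aryl ether may be deprotonated in competition with C7, and the acetal may be lost under the silyl triflate. The fallback puts the silicon in before the oxepine exists and sets out from 6. A second directed ortho-metalation (s-BuLi, TMEDA, −78 °C) at either of the two equivalent positions flanked by a carbamate and the acetal gives the aryllithium F4, and TMSCl gives 5-(methoxymethoxy)-2-(prop-2-en-1-yl)-4-(trimethylsilyl)-1,3-phenylene bis(N,N-diethylcarbamate) F5. LiAlH4 frees the diol 5-(methoxymethoxy)-2-(prop-2-en-1-yl)-4-(trimethylsilyl)benzene-1,3-diol F6. Etherification with one equivalent of 8 should favour the hydroxyl remote from silicon, which has one ortho substituent instead of two, and give 3-(methoxymethoxy)-5-[(2-methylprop-2-en-1-yl)oxy]-6-(prop-2-en-1-yl)-2-(trimethylsilyl)phenol F7. Ring-closing metathesis (second-generation Grubbs catalyst) then delivers 16, now isolated, and triflation as in the second half of step 9 rejoins the route at 17.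

Step 5. Both equivalent phenols may be alkylated, and the electron-rich ring may be C-alkylated, so that little mono-ether is obtained. The fallback lets the ring closure do the differentiation and sets out from 7. Exhaustive etherification (excess 8, K2CO3, DMF) gives the bis-ether 5-(methoxymethoxy)-1,3-bis[(2-methylprop-2-en-1-yl)oxy]-2-(prop-2-en-1-yl)benzene F8. Ring-closing metathesis (second-generation Grubbs catalyst) can close only one seven-membered ring and gives 8-(methoxymethoxy)-3-methyl-6-[(2-methylprop-2-en-1-yl)oxy]-2,5-dihydro-1-benzoxepine F9. Pd(PPh3)4 with morpholine then removes the remaining acyclic 2-methylallyl ether (Tsuji–Trost-type deallylation); the endocyclic trisubstituted allylic ether should ionise far more slowly and re-close if it does. The route is rejoined at 10.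

Further compounds
F1 | step 12 | 3-[3,4-bis(methoxymethoxy)phenyl]-N-methoxy-N-methylpropanamide | CON(C)C(=O)CCc1ccc(OCOC)c(OCOC)c1
F2 | step 12 | lithium hemiaminal adduct of 13 and F1 | CC1=CCc2c(OC(=O)N(C(C)C)[Si](C)(C)C(C)(C)C)c(C(O[Li])(N(C)OC)CCc3ccc(OCOC)c(OCOC)c3)c(OCOC)cc2OC1
F3 | step 12 | 7-{3-[3,4-bis(methoxymethoxy)phenyl]propanoyl}-8-(methoxymethoxy)-3-methyl-2,5-dihydro-1-benzoxepin-6-yl N-(propan-2-yl)carbamate | CC1=CCc2c(OC(=O)NC(C)C)c(C(=O)CCc3ccc(OCOC)c(OCOC)c3)c(OCOC)cc2OC1
F4 | step 8 | [2,4-bis(diethylcarbamoyloxy)-6-(methoxymethoxy)-3-(prop-2-en-1-yl)phenyl]lithium | C=CCc1c(OC(=O)N(CC)CC)cc(OCOC)c([Li])c1OC(=O)N(CC)CC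
F5 | step 8 | 5-(methoxymethoxy)-2-(prop-2-en-1-yl)-4-(trimethylsilyl)-1,3-phenylene bis(N,N-diethylcarbamate) | C=CCc1c(OC(=O)N(CC)CC)cc(OCOC)c([Si](C)(C)C)c1OC(=O)N(CC)CC
F6 | step 8 | 5-(methoxymethoxy)-2-(prop-2-en-1-yl)-4-(trimethylsilyl)benzene-1,3-diol | C=CCc1c(O)cc(OCOC)c([Si](C)(C)C)c1O
F7 | step 8 | 3-(methoxymethoxy)-5-[(2-methylprop-2-en-1-yl)oxy]-6-(prop-2-en-1-yl)-2-(trimethylsilyl)phenol | C=CCc1c(OCC(C)=C)cc(OCOC)c([Si](C)(C)C)c1O
F8 | step 5 | 5-(methoxymethoxy)-1,3-bis[(2-methylprop-2-en-1-yl)oxy]-2-(prop-2-en-1-yl)benzene | C=CCc1c(OCC(C)=C)cc(OCOC)cc1OCC(C)=C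
F9 | step 5 | 8-(methoxymethoxy)-3-methyl-6-[(2-methylprop-2-en-1-yl)oxy]-2,5-dihydro-1-benzoxepine | CC1=CCc2c(OCC(C)=C)cc(OCOC)cc2OC1
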